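**Strategy.** The decalin is cut across both rings at C5–C10 and C8–C9. Ring A holds its C6=C7 alkene directly beside quaternary C5, and ring B holds an oxygen at C1 beside C10. A vinyl ketone at C1 (C9=C10) and an (E)-diene spanning C5–C8 can therefore fold into rings A and B in one thermal intramolecular Diels–Alder reaction, which also creates the C5 quaternary centre under control of the C4 stereocentre. The precursor is the acyclic (5S,6R,7E)-5-silyloxy-6,7-dimethyldeca-1,7,9-trien-3-one, whose two stereocentres come from one anti-selective propargylation. After ring formation only redox adjustments, an acetone aldol condensation, an ester exchange and a final singlet-oxygen ene reaction remain.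

Key step: step 9

Remark: ring compounds are described with the numbering of the target (ring A = C5–C10; ring B = C1–C5 and C10; C1 carbinol, C3 acyloxy carbon, methyl groups on C4 and C5); β denotes the face of the C5 methyl group.
Assumption: the propargylation of step 2 takes its usual steric course (anti adduct, overall inversion at the propargylic carbon), so that the (S)-mesylate leads to the (3S,4R) alcohol 5.

Step 1
Reactants: 1 (S)-but-3-yn-2-ol
Product: 2 (S)-but-3-yn-2-yl methanesulfonate
Conditions: MsCl, Et3N, CH2Cl2, −78 °C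
Reagents that add atoms: methanesulfonyl chloride, CS(=O)(=O)Cl
Why: O-sulfonylation of the propargylic alcohol does not break the C–O bond, so the (S) configuration is kept.

Step 2
Reactants: 2 (S)-but-3-yn-2-yl methanesulfonate; 3 3-[(tert-butyldimethylsilyl)oxy]propanal
Product: 5 (3S,4R)-1-[(tert-butyldimethylsilyl)oxy]-4-methylhex-5-yn-3-ol, via allenylindium reagent 4 (not isolated)
Conditions: Pd(dppf)Cl2 (5 mol %), InI, THF–HMPA 3:1, rt; then H2O
Reagents that add atoms: none
Why: Marshall–Tamaru propargylation, in which zerovalent palladium displaces the mesylate anti (SN2′), the allenylpalladium is transmetalated to indium and the allenylindium adds to the aldehyde through a cyclic SE2′ transition state, which should transfer the mesylate chirality with overall inversion to the methyl-bearing carbon (4R) and set the carbinol anti to it (3S).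

Step 3
Reactants: 5 (3S,4R)-1-[(tert-butyldimethylsilyl)oxy]-4-methylhex-5-yn-3-ol
Product: 6 (3R,4S)-4,6-bis[(tert-butyldimethylsilyl)oxy]-3-methylhex-1-yne
Conditions: TBSOTf, 2,6-lutidine, CH2Cl2, −78 → 0 °C
Reagents that add atoms: tert-butyldimethylsilyl trifluoromethanesulfonate, CC(C)(C)[Si](C)(C)OS(=O)(=O)C(F)(F)F
Why: Silylation of the secondary alcohol with a silyl triflate touches no stereocentre.

Step 4
Reactants: 6 (3R,4S)-4,6-bis[(tert-butyldimethylsilyl)oxy]-3-methylhex-1-yne; 7 vinyl bromide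
Product: 9 (3E,5R,6S)-6,8-bis[(tert-butyldimethylsilyl)oxy]-4,5-dimethylocta-1,3-diene, via alkenylalane 8 (not isolated)
Conditions: Me3Al, Cp2ZrCl2 (0.25 equiv), CH2Cl2, 0 °C → rt; then 7, Pd(PPh3)4 (5 mol %), ZnCl2, THF, rt
Reagents that add atoms: trimethylaluminium, C[Al](C)C
Why: Negishi carboalumination adds methyl and aluminium syn with aluminium at the terminal carbon, and the alkenylalane is then cross-coupled with vinyl bromide under palladium catalysis with retention, which fixes the (E)-geometry of the trisubstituted C5=C6 bond (target numbering).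

Step 5
Reactants: 9 (3E,5R,6S)-6,8-bis[(tert-butyldimethylsilyl)oxy]-4,5-dimethylocta-1,3-diene
Product: 10 (3S,4R,5E)-3-[(tert-butyldimethylsilyl)oxy]-4,5-dimethylocta-5,7-dien-1-ol
Conditions: HF·pyridine, pyridine, THF, 0 °C
Reagents that add atoms: none
Why: Buffered fluoride desilylation is much faster at the unhindered primary silyl ether than at the secondary one next to the methyl-bearing carbon.

Step 6
Reactants: 10 (3S,4R,5E)-3-[(tert-butyldimethylsilyl)oxy]-4,5-dimethylocta-5,7-dien-1-ol
Product: 11 (3S,4R,5E)-3-[(tert-butyldimethylsilyl)oxy]-4,5-dimethylocta-5,7-dienal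
Conditions: Dess–Martin periodinane, pyridine, CH2Cl2, 0 °C → rt
Reagents that add atoms: none
Why: Dess–Martin oxidation of the primary alcohol under buffered, non-enolising conditions should leave the β-silyloxy aldehyde and both stereocentres intact.

Step 7
Reactants: 11 (3S,4R,5E)-3-[(tert-butyldimethylsilyl)oxy]-4,5-dimethylocta-5,7-dienal; 12 vinylmagnesium bromide
Product: 13 (5S,6R,7E)-5-[(tert-butyldimethylsilyl)oxy]-6,7-dimethyldeca-1,7,9-trien-3-ol (both C3 epimers)
Conditions: THF, −78 °C; then H2O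
Reagents that add atoms: none
Why: 1,2-Addition of the vinyl Grignard reagent to the aldehyde gives the allylic alcohol, whose new carbinol centre is removed in the next step and needs no control.

Step 8
Reactants: 13 (5S,6R,7E)-5-[(tert-butyldimethylsilyl)oxy]-6,7-dimethyldeca-1,7,9-trien-3-ol
Product: 14 (5S,6R,7E)-5-[(tert-butyldimethylsilyl)oxy]-6,7-dimethyldeca-1,7,9-trien-3-one
Conditions: Dess–Martin periodinane, pyridine, CH2Cl2, 0 °C; used at once
Reagents that add atoms: none
Why: Dess–Martin oxidation of the allylic alcohol gives the vinyl ketone under neutral conditions that should not eliminate the β-silyloxy group.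

Step 9
Reactants: 14 (5S,6R,7E)-5-[(tert-butyldimethylsilyl)oxy]-6,7-dimethyldeca-1,7,9-trien-3-one
Product: 15 (3S,4R,4aR,8aR)-3-[(tert-butyldimethylsilyl)oxy]-4,4a-dimethyl-3,4,4a,7,8,8a-hexahydronaphthalen-1(2H)-one (cis-fused; 3β-silyloxy, 4β,5β-dimethyl, Δ6, C1 ketone)
Conditions: PhMe (0.01 M), BHT (cat.), 80 °C
Reagents that add atoms: none
Why: A concerted, asynchronous [4+2] cycloaddition in which the (E)-diene C5=C6–C7=C8 adds suprafacially to the vinyl ketone C9=C10 (C8–C9 bonding ahead of C5–C10); the closest known reaction type is the thermal type 1 intramolecular Diels–Alder reaction of 1,7,9-decatrien-3-ones, including dienes with a disubstituted terminus that deliver an angular methyl group. Ring A closes as the new six-membered cyclohexene (alkene left at C6=C7) and ring B closes at the same time as a fused six-membered ring through the four-atom tether C4–C3–C2–C1, which folds boat-like with its carbonyl endo and so gives the cis ring fusion. C10 is set by this endo mode and is of no consequence, because it becomes sp2 in step 10. C5 is set by the C4 stereocentre: the inner position at C4, beneath C2 and beside H-6, should hold only hydrogen, so the C4 methyl sits on the outer side and the dienophile adds to the diene face that leaves the C5 methyl cis to it, while the C3 silyloxy group, cis to that methyl, also points outward with its C–O dipole opposed to the carbonyl. The selectivity needed is therefore diene-face selectivity alone, since regiochemistry is fixed by the tether and the (E)-geometry from step 4 places the tether outside and the C5 methyl inside the diene, which slows the reaction but decides which substituent becomes angular. Heat without a Lewis acid is chosen so that the β-silyloxy ketone is not eliminated, and BHT suppresses polymerisation of the enone.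

Step 10
Reactants: 15 (3S,4R,4aR,8aR)-3-[(tert-butyldimethylsilyl)oxy]-4,4a-dimethyl-3,4,4a,7,8,8a-hexahydronaphthalen-1(2H)-one
Product: 17 (3S,4R,4aR)-3-[(tert-butyldimethylsilyl)oxy]-4,4a-dimethyl-3,4,4a,7-tetrahydronaphthalen-1(2H)-one (6,9-dien-1-one), via silyl enol ether 16 (not isolated)
Conditions: TMSOTf, Et3N, CH2Cl2, 0 °C → rt; then Pd(OAc)2, MeCN, rt
Reagents that add atoms: none
Why: Saegusa–Ito oxidation, in which equilibrating silylation should favour the tetrasubstituted C1=C10 enol ether (the C2 side is disfavoured by the adjacent C3–O bond) and the palladium enolate at C10 can eliminate only toward C9, which erases the C10 stereocentre and gives the C9=C10 enone.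

Step 11
Reactants: 17 (3S,4R,4aR)-3-[(tert-butyldimethylsilyl)oxy]-4,4a-dimethyl-3,4,4a,7-tetrahydronaphthalen-1(2H)-one
Product: 18 (1R,3S,4R,4aR)-3-[(tert-butyldimethylsilyl)oxy]-4,4a-dimethyl-1,2,3,4,4a,7-hexahydronaphthalen-1-ol (1β-ol)
Conditions: NaBH4, CeCl3·7H2O, MeOH, −78 °C
Reagents that add atoms: none
Why: Luche 1,2-reduction of the enone, in which hydride should attack C1 from the α face because the β face is flanked in 1,3 relationships by the axial C5 methyl (fixed axial on ring B by the C9=C10 bond) and the C3 silyloxy group, which sets the (1R) β-alcohol.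

Step 12
Reactants: 18 (1R,3S,4R,4aR)-3-[(tert-butyldimethylsilyl)oxy]-4,4a-dimethyl-1,2,3,4,4a,7-hexahydronaphthalen-1-ol
Product: 19 1-O-[2-(trimethylsilyl)ethoxy]methyl (SEM) ether of 18
Conditions: SEMCl, iPr2NEt, Bu4NI (cat.), CH2Cl2, 40 °C
Reagents that add atoms: 2-(trimethylsilyl)ethoxymethyl chloride, C[Si](C)(C)CCOCCl
Why: O-alkylation with the small, reactive chloromethyl ether protects the hindered allylic alcohol as an acetal that is stable to oxidants, base and fluoride at room temperature.

Step 13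
Reactants: 19 1-O-SEM ether of 18
Product: 20 (4aR,5R,6S,8R)-6-[(tert-butyldimethylsilyl)oxy]-4a,5-dimethyl-8-{[2-(trimethylsilyl)ethoxy]methoxy}-5,6,7,8-tetrahydronaphthalen-2(4aH)-one (6,9-dien-8-one)
Conditions: t-BuOOH (70% aq.), CrO3 (10 mol %), CH2Cl2, rt
Reagents that add atoms: tert-butyl hydroperoxide, CC(C)(C)OO
Why: Chromium-catalysed allylic oxidation with tert-butyl hydroperoxide should occur at the doubly allylic C8 methylene, the weakest C–H bond, and give the cross-conjugated dienone, since aromatisation is blocked by quaternary C5.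

Step 14
Reactants: 20 (4aR,5R,6S,8R)-6-[(tert-butyldimethylsilyl)oxy]-4a,5-dimethyl-8-{[2-(trimethylsilyl)ethoxy]methoxy}-5,6,7,8-tetrahydronaphthalen-2(4aH)-one
Product: 21 (4aR,5R,6S,8R)-6-[(tert-butyldimethylsilyl)oxy]-4a,5-dimethyl-8-{[2-(trimethylsilyl)ethoxy]methoxy}-4,4a,5,6,7,8-hexahydronaphthalen-2(3H)-one (9-en-8-one)
Conditions: H2 (1 atm), RhCl(PPh3)3 (cat.), PhH–EtOH, rt
Reagents that add atoms: none
Why: Homogeneous hydrogenation with RhCl(PPh3)3 reduces the disubstituted C6=C7 bond of a cross-conjugated cyclohexadienone much faster than the trisubstituted C9=C10 bond.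

Step 15
Reactants: 21 (4aR,5R,6S,8R)-6-[(tert-butyldimethylsilyl)oxy]-4a,5-dimethyl-8-{[2-(trimethylsilyl)ethoxy]methoxy}-4,4a,5,6,7,8-hexahydronaphthalen-2(3H)-one; 22 acetone
Product: 24 3-(2-hydroxypropan-2-yl) derivative of 21 (C7 aldol; both C7 epimers), via lithium dienolate 23 (not isolated)
Conditions: LDA, THF, −78 °C; ZnCl2; 22, −78 °C; AcOH
Reagents that add atoms: none
Why: Kinetic deprotonation at C7 gives the cross-conjugated dienolate, which undergoes aldol addition to acetone (ZnCl2 suppresses the retro-aldol reaction), and the new C7 centre is transient.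

Step 16
Reactants: 24 3-(2-hydroxypropan-2-yl) derivative of 21
Product: 26 (4aR,5R,6S,8R)-6-[(tert-butyldimethylsilyl)oxy]-4a,5-dimethyl-3-(propan-2-ylidene)-8-{[2-(trimethylsilyl)ethoxy]methoxy}-4,4a,5,6,7,8-hexahydronaphthalen-2(3H)-one, via tertiary mesylate 25 (not isolated)
Conditions: MsCl, Et3N, CH2Cl2, 0 °C; then DBU, rt
Reagents that add atoms: none
Why: Aldol dehydration by mesylation of the tertiary alcohol and E1cB elimination gives the conjugated C7=C11 alkene regiospecifically, because only H-7 is acidic.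

Step 17
Reactants: 26 (4aR,5R,6S,8R)-6-[(tert-butyldimethylsilyl)oxy]-4a,5-dimethyl-3-(propan-2-ylidene)-8-{[2-(trimethylsilyl)ethoxy]methoxy}-4,4a,5,6,7,8-hexahydronaphthalen-2(3H)-one
Product: 27 (4aR,5R,6S,8R)-6-hydroxy-4a,5-dimethyl-3-(propan-2-ylidene)-8-{[2-(trimethylsilyl)ethoxy]methoxy}-4,4a,5,6,7,8-hexahydronaphthalen-2(3H)-one (free 3β-OH)
Conditions: TBAF, AcOH, THF, rt
Reagents that add atoms: none
Why: Buffered fluoride cleaves the secondary silyl ether, whereas the SEM ether is inert to fluoride at room temperature.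

Step 18
Reactants: 27 (4aR,5R,6S,8R)-6-hydroxy-4a,5-dimethyl-3-(propan-2-ylidene)-8-{[2-(trimethylsilyl)ethoxy]methoxy}-4,4a,5,6,7,8-hexahydronaphthalen-2(3H)-one; 28 angelic acid [(Z)-2-methylbut-2-enoic acid]
Product: 30 3-O-angelate of 27, via mixed anhydride 29 (not isolated)
Conditions: 2,4,6-Cl3C6H2COCl, Et3N, PhMe, rt; then 27, PhMe, 75 °C (no DMAP)
Reagents that add atoms: none
Why: Yamaguchi esterification through the mixed anhydride, run without a nucleophilic catalyst so that the (Z)-enoate should not isomerise, keeps the C3 configuration because the C–O bond is not broken.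

Step 19
Reactants: 30 3-O-angelate of 27
Product: 31 (1R,3S,4R,5R)-3-angeloyloxy-1-hydroxy-4,5-dimethyl-7-(propan-2-ylidene)-9-en-8-one (target numbering)
Conditions: MgBr2·OEt2, MeNO2–Et2O, rt; aq. work-up
Reagents that add atoms: none
Why: Lewis-acid cleavage of the SEM acetal with MgBr2 is a mild deprotection that should spare the ester, the dienone and the allylic alcohol.

Step 20
Reactants: 31 (1R,3S,4R,5R)-3-angeloyloxy-1-hydroxy-4,5-dimethyl-7-(propan-2-ylidene)-9-en-8-one
Product: 32 CNP0300636.1, (1R,3S,4R,5R)-3-angeloyloxy-7-(2-hydroperoxypropan-2-yl)-1-hydroxy-4,5-dimethyl-6,9-dien-8-one (target numbering)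
Conditions: O2, tetraphenylporphyrin (cat.), hν (>500 nm), CH2Cl2, 0 °C
Reagents that add atoms: dioxygen (as singlet oxygen), O=O
Why: Schenck ene reaction of singlet oxygen with the s-cis α-alkylidene ketone, in which oxygen should bond to C11 and abstract H-6 from the group geminal to the carbonyl, moving the alkene to C6=C7 without forming a stereocentre.

**Compound list**

1 | (S)-but-3-yn-2-ol | C[C@H](O)C#C | starting material
2 | (S)-but-3-yn-2-yl methanesulfonate | C[C@H](OS(C)(=O)=O)C#C | intermediate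
3 | 3-[(tert-butyldimethylsilyl)oxy]propanal | O=CCCO[Si](C)(C)C(C)(C)C | starting material
4 | (aR)-buta-1,2-dien-1-ylindium iodide methanesulfonate (allenylindium reagent) | CC([H])=[C@]=C([H])[In](I)OS(C)(=O)=O | intermediate
5 | (3S,4R)-1-[(tert-butyldimethylsilyl)oxy]-4-methylhex-5-yn-3-ol | CC(C)(C)[Si](C)(C)OCC[C@H](O)[C@H](C)C#C | intermediate
6 | (3R,4S)-4,6-bis[(tert-butyldimethylsilyl)oxy]-3-methylhex-1-yne | CC(C)(C)[Si](C)(C)OCC[C@H](O[Si](C)(C)C(C)(C)C)[C@H](C)C#C | intermediate
7 | vinyl bromide | C=CBr | starting material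
8 | (E)-alkenyl(dimethyl)alane from 6 | CC(C)(C)[Si](C)(C)OCC[C@H](O[Si](C)(C)C(C)(C)C)[C@H](C)/C(C)=C/[Al](C)C | intermediate
9 | (3E,5R,6S)-6,8-bis[(tert-butyldimethylsilyl)oxy]-4,5-dimethylocta-1,3-diene | CC(C)(C)[Si](C)(C)OCC[C@H](O[Si](C)(C)C(C)(C)C)[C@H](C)/C(C)=C/C=C | intermediate
10 | (3S,4R,5E)-3-[(tert-butyldimethylsilyl)oxy]-4,5-dimethylocta-5,7-dien-1-ol | OCC[C@H](O[Si](C)(C)C(C)(C)C)[C@H](C)/C(C)=C/C=C | intermediate
11 | (3S,4R,5E)-3-[(tert-butyldimethylsilyl)oxy]-4,5-dimethylocta-5,7-dienal | O=CC[C@H](O[Si](C)(C)C(C)(C)C)[C@H](C)/C(C)=C/C=C | intermediate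
12 | vinylmagnesium bromide | C=C[Mg]Br | starting material
13 | (5S,6R,7E)-5-[(tert-butyldimethylsilyl)oxy]-6,7-dimethyldeca-1,7,9-trien-3-ol (C3 epimers) | C=CC(O)C[C@H](O[Si](C)(C)C(C)(C)C)[C@H](C)/C(C)=C/C=C | intermediate
14 | (5S,6R,7E)-5-[(tert-butyldimethylsilyl)oxy]-6,7-dimethyldeca-1,7,9-trien-3-one | C=CC(=O)C[C@H](O[Si](C)(C)C(C)(C)C)[C@H](C)/C(C)=C/C=C | intermediate
15 | (3S,4R,4aR,8aR)-3-[(tert-butyldimethylsilyl)oxy]-4,4a-dimethyl-3,4,4a,7,8,8a-hexahydronaphthalen-1(2H)-one | CC(C)(C)[Si](C)(C)O[C@H]1CC(=O)[C@@H]2CCC=C[C@]2(C)[C@H]1C | intermediate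
16 | trimethylsilyl enol ether of 15 (C1=C10) | CC(C)(C)[Si](C)(C)O[C@H]1CC(O[Si](C)(C)C)=C2CCC=C[C@]2(C)[C@H]1C | intermediate
17 | (3S,4R,4aR)-3-[(tert-butyldimethylsilyl)oxy]-4,4a-dimethyl-3,4,4a,7-tetrahydronaphthalen-1(2H)-one | CC(C)(C)[Si](C)(C)O[C@H]1CC(=O)C2=CCC=C[C@]2(C)[C@H]1C | intermediate
18 | (1R,3S,4R,4aR)-3-[(tert-butyldimethylsilyl)oxy]-4,4a-dimethyl-1,2,3,4,4a,7-hexahydronaphthalen-1-ol | CC(C)(C)[Si](C)(C)O[C@H]1C[C@@H](O)C2=CCC=C[C@]2(C)[C@H]1C | intermediate
19 | 1-O-[2-(trimethylsilyl)ethoxy]methyl ether of 18 | CC(C)(C)[Si](C)(C)O[C@H]1C[C@@H](OCOCC[Si](C)(C)C)C2=CCC=C[C@]2(C)[C@H]1C | intermediate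
20 | (4aR,5R,6S,8R)-6-[(tert-butyldimethylsilyl)oxy]-4a,5-dimethyl-8-{[2-(trimethylsilyl)ethoxy]methoxy}-5,6,7,8-tetrahydronaphthalen-2(4aH)-one | CC(C)(C)[Si](C)(C)O[C@H]1C[C@@H](OCOCC[Si](C)(C)C)C2=CC(=O)C=C[C@]2(C)[C@H]1C | intermediate
21 | (4aR,5R,6S,8R)-6-[(tert-butyldimethylsilyl)oxy]-4a,5-dimethyl-8-{[2-(trimethylsilyl)ethoxy]methoxy}-4,4a,5,6,7,8-hexahydronaphthalen-2(3H)-one | CC(C)(C)[Si](C)(C)O[C@H]1C[C@@H](OCOCC[Si](C)(C)C)C2=CC(=O)CC[C@]2(C)[C@H]1C | intermediate
22 | acetone | CC(C)=O | starting material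
23 | lithium dienolate of 21 (C7=C8–OLi) | CC(C)(C)[Si](C)(C)O[C@H]1C[C@@H](OCOCC[Si](C)(C)C)C2=CC(O[Li])=CC[C@]2(C)[C@H]1C | intermediate
24 | 3-(2-hydroxypropan-2-yl) derivative of 21 (C7 epimers) | CC(C)(C)[Si](C)(C)O[C@H]1C[C@@H](OCOCC[Si](C)(C)C)C2=CC(=O)C(C(C)(C)O)C[C@]2(C)[C@H]1C | intermediate
25 | tertiary methanesulfonate of 24 | CC(C)(C)[Si](C)(C)O[C@H]1C[C@@H](OCOCC[Si](C)(C)C)C2=CC(=O)C(C(C)(C)OS(C)(=O)=O)C[C@]2(C)[C@H]1C | intermediate
26 | (4aR,5R,6S,8R)-6-[(tert-butyldimethylsilyl)oxy]-4a,5-dimethyl-3-(propan-2-ylidene)-8-{[2-(trimethylsilyl)ethoxy]methoxy}-4,4a,5,6,7,8-hexahydronaphthalen-2(3H)-one | CC(C)(C)[Si](C)(C)O[C@H]1C[C@@H](OCOCC[Si](C)(C)C)C2=CC(=O)C(=C(C)C)C[C@]2(C)[C@H]1C | intermediate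
27 | (4aR,5R,6S,8R)-6-hydroxy-4a,5-dimethyl-3-(propan-2-ylidene)-8-{[2-(trimethylsilyl)ethoxy]methoxy}-4,4a,5,6,7,8-hexahydronaphthalen-2(3H)-one | O[C@H]1C[C@@H](OCOCC[Si](C)(C)C)C2=CC(=O)C(=C(C)C)C[C@]2(C)[C@H]1C | intermediate
28 | angelic acid, (Z)-2-methylbut-2-enoic acid | C/C=C(/C)C(=O)O | starting material
29 | (Z)-2-methylbut-2-enoic 2,4,6-trichlorobenzoic anhydride | C/C=C(/C)C(=O)OC(=O)c1c(Cl)cc(Cl)cc1Cl | intermediate
30 | 3-O-angelate of 27 | C/C=C(/C)C(=O)O[C@H]1C[C@@H](OCOCC[Si](C)(C)C)C2=CC(=O)C(=C(C)C)C[C@]2(C)[C@H]1C | intermediate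
31 | (1R,3S,4R,5R)-3-angeloyloxy-1-hydroxy-4,5-dimethyl-7-(propan-2-ylidene)-9-en-8-one (target numbering) | C/C=C(/C)C(=O)O[C@H]1C[C@@H](O)C2=CC(=O)C(=C(C)C)C[C@]2(C)[C@H]1C | intermediate
32 | CNP0300636.1 | C/C=C(/C)C(=O)O[C@H]1C[C@@H](O)C2=CC(=O)C(C(C)(C)OO)=C[C@]2(C)[C@H]1C | target

**Total step count:** 20
**Longest linear sequence:** 20 steps (1 → 32)

**Steps most likely to fail**

1. Step 9 (key step). The dienophile may add to the other diene face, with the C4 methyl taking the inner position, which would give the C5 epimer. Because the inside methyl at C5 slows ring closure, the enone may also polymerise or the diene may undergo a [1,5]-hydrogen shift. The fallback sets out from 14 and returns at 15, and replaces the neutral enone by a cationic dienophile. Treatment of 14 with 1,2-bis(trimethylsilyloxy)ethane and catalytic TMSOTf in CH2Cl2 at −78 °C should give the 2-vinyl-1,3-dioxolane F1. Under the same acid F1 should ionise to a 2-alkoxyallyl cation and undergo the ionic intramolecular Diels–Alder reaction to the dioxolane of the octalinone F2. PPTS in wet acetone then releases 15. The cation bonds C9 to C8 well ahead of C10 to C5, so the tether is looser in the transition state and the inner position at C4 should be left to hydrogen, and the reaction runs about 150 °C colder.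

2. Step 10. Silylation may go toward C2 and not C10, or the C3 silyloxy group may be lost by β-elimination; the skipped dienone 17 may also drift into conjugation. The fallback sets out from 15 and returns at 20, and reverses the order of the two oxidations so that the new alkene is formed between two carbonyl groups. CrO3 (cat.)/t-BuOOH should oxidise the allylic C8 methylene of 15 to the 6-ene-1,8-dione F3. TMSOTf/Et3N should convert both ketones into the bis(trimethylsilyl) trienol ether F4, in which enolisation of C1 toward C10 is favoured by conjugation with the C8 dienol ether. DDQ oxidises F4 to the ene-dione F5. Luche reduction of the C1 carbonyl, the less conjugated of the two, should give the 1β-hydroxy dienone F6, and SEM protection as in step 12 gives 20.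

3. Step 18. Acylation of the hindered C3 hydroxyl may be slow, and the (Z)-enoate may isomerise to the (E)-enoate (tiglate) under forcing conditions. The fallback sets out from 27 and returns at 30, and builds the (Z)-alkene on the alcohol. Esterification of 27 with 2-[bis(2,2,2-trifluoroethoxy)phosphoryl]propanoic acid (DCC, DMAP, CH2Cl2) gives the phosphonopropanoate F7. Still–Gennari olefination of F7 with acetaldehyde (KHMDS, 18-crown-6, THF, −78 °C) should then give the angelate 30 with (Z)-selectivity.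

**Further compounds**

F1 | step 9 | 2-vinyl-1,3-dioxolane (ethylene ketal) of 14 | C=CC1(OCCO1)C[C@H](O[Si](C)(C)C(C)(C)C)[C@H](C)/C(C)=C/C=C
F2 | step 9 | ethylene ketal of 15 | CC(C)(C)[Si](C)(C)O[C@H]1CC2(OCCO2)[C@@H]3CCC=C[C@]3(C)[C@H]1C
F3 | step 10 | cis-fused 3β-silyloxy-4β,5β-dimethyl-6-ene-1,8-dione | CC(C)(C)[Si](C)(C)O[C@H]1CC(=O)[C@@H]2CC(=O)C=C[C@]2(C)[C@H]1C
F4 | step 10 | 1,8-bis(trimethylsilyloxy)-1(10),6,8-triene from F3 | CC(C)(C)[Si](C)(C)O[C@H]1CC(O[Si](C)(C)C)=C2C=C(O[Si](C)(C)C)C=C[C@]2(C)[C@H]1C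
F5 | step 10 | 3β-silyloxy-4β,5β-dimethyl-6,9-diene-1,8-dione | CC(C)(C)[Si](C)(C)O[C@H]1CC(=O)C2=CC(=O)C=C[C@]2(C)[C@H]1C
F6 | step 10 | 1β-hydroxy-3β-silyloxy-4β,5β-dimethyl-6,9-dien-8-one | CC(C)(C)[Si](C)(C)O[C@H]1C[C@@H](O)C2=CC(=O)C=C[C@]2(C)[C@H]1C
F7 | step 18 | 3-O-{2-[bis(2,2,2-trifluoroethoxy)phosphoryl]propanoate} of 27 (both epimers at the phosphonate carbon) | CC(C(=O)O[C@H]1C[C@@H](OCOCC[Si](C)(C)C)C2=CC(=O)C(=C(C)C)C[C@]2(C)[C@H]1C)P(=O)(OCC(F)(F)F)OCC(F)(F)F
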